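**Strategy**

Everything rests on cutting the bond between C5 of the central ring (the 2-benzylresorcinol monomethyl ether) and the neighbouring CH2 of the two-carbon bridge. C5 is meta to both ring oxygens, so electrophilic substitution cannot reach it; a C5 bromide, inherited from 4-bromo-2,6-dimethoxybenzaldehyde, takes its place. The key step is a one-pot hydroboration/B-alkyl Suzuki–Miyaura coupling: 9-BBN turns the vinyl group of 3-vinylphenol into the primary alkylborane of the CH2–CH2 bridge, which couples with unprotected 5-bromo-2-(4-hydroxybenzyl)-3-methoxyphenol to give the target directly. The OMe/OH difference is set beforehand by chelation-controlled demethylation ortho to the aldehyde.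

Key step: step 4

Assumption (remark on the chemistry): Grignard reagent 3 is racemic at its acetal carbon, so 4 is expected as a mixture of diastereomers. Both stereocentres are removed in step 3, and the target has no stereocentre. Compounds 1, 3 (as a THF solution) and 6 are taken as purchasable.

**Route**

Step 1
Reactants: 1 4-bromo-2,6-dimethoxybenzaldehyde
Product: 2 4-bromo-2-hydroxy-6-methoxybenzaldehyde
Conditions: BCl3 (1.2 equiv, 1 M in CH2Cl2), CH2Cl2, −78 °C → 0 °C; then H2O
Reagents that add atoms: none
Why: Chelation-controlled Lewis-acid ether cleavage (selective demethylation ortho to an aryl carbonyl group): BCl3 bridges the formyl oxygen and one ortho methoxy group, chloride removes that methyl group, and the resulting six-membered aryloxyboron chelate ties up the carbonyl so the second methoxy group should survive.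

Step 2
Reactants: 2 4-bromo-2-hydroxy-6-methoxybenzaldehyde, 3 [4-(oxan-2-yloxy)phenyl]magnesium bromide
Product: 4 5-bromo-2-{hydroxy[4-(oxan-2-yloxy)phenyl]methyl}-3-methoxyphenol
Conditions: 3 (2.3 equiv, 0.5 M in THF), THF, 0 °C → rt; then pH 7 aqueous buffer
Reagents that add atoms: none
Why: Grignard 1,2-addition to an aldehyde: the first equivalent of 3 deprotonates the phenol and the second adds to the formyl group of the magnesium phenoxide, an aryl Grignard reagent does not exchange with the aryl bromide at this temperature, and the new carbinol centre forms without control (diastereomer mixture), which is irrelevant because it is removed in step 3.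

Step 3
Reactants: 4 5-bromo-2-{hydroxy[4-(oxan-2-yloxy)phenyl]methyl}-3-methoxyphenol
Product: 5 5-bromo-2-[(4-hydroxyphenyl)methyl]-3-methoxyphenol
Conditions: Et3SiH (4 equiv), TFA (10 equiv), CH2Cl2, 0 °C → rt
Reagents that add atoms: none
Why: Ionic hydrogenation (Et3SiH/TFA deoxygenation of a benzhydrol): TFA ionises the doubly benzylic alcohol to a cation stabilised by the ortho-OH, ortho-OMe and para-alkoxy groups, the silane delivers hydride to it, and the same acid cleaves the aryl THP acetal, whose oxocarbenium ion is likewise reduced to oxane.

Step 4
Reactants: 5 5-bromo-2-[(4-hydroxyphenyl)methyl]-3-methoxyphenol, 6 3-vinylphenol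
Product: 8 5-[2-(3-hydroxyphenyl)ethyl]-2-[(4-hydroxyphenyl)methyl]-3-methoxyphenol, via bis(9-BBN) adduct 7 (not isolated)
Conditions: 6 (1.5 equiv), 9-BBN (0.5 M in THF, 3.3 equiv), THF, 0 °C → rt; then 5, Pd(OAc)2 (5 mol%), SPhos (10 mol%), 3 M aq. K3PO4, THF, 65 °C; aq. NH4Cl work-up
Reagents that add atoms: none
Why: 9-BBN first borylates the phenol O–H of 6 (loss of H2) and then adds across the vinyl group with boron on the terminal carbon to give 7; Pd(0)/SPhos inserts into the C5–Br bond of 5, base-activated 7 transfers its primary 2-arylethyl group to palladium, reductive elimination forms the aryl C5–CH2 bond, and the aqueous base hydrolyses the O–B bond. The closest known reaction type is the one-pot hydroboration/B-alkyl Suzuki–Miyaura coupling of styrenes with aryl bromides to give bibenzyls. No ring is closed and no stereocentre is formed. The step needs anti-Markovnikov regioselectivity in the hydroboration, secured by the bulk of 9-BBN on a terminal styrene, and transfer of the primary alkyl group in preference to the secondary bicyclic B–C bonds, which is inherent to B-alkyl-9-BBN reagents. It also needs reductive elimination to outrun β-hydride elimination of the 2-arylethylpalladium species, which the bulky electron-rich biarylphosphine should secure, and it needs the single C–Br bond to react in the presence of three free phenols, which are carried as phenoxides in the aqueous base.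

**Compound list**

1 | 4-bromo-2,6-dimethoxybenzaldehyde | COc1cc(Br)cc(OC)c1C=O | starting material
2 | 4-bromo-2-hydroxy-6-methoxybenzaldehyde | COc1cc(Br)cc(O)c1C=O | intermediate
3 | [4-(oxan-2-yloxy)phenyl]magnesium bromide (racemic, THF solution) | Br[Mg]c1ccc(OC2CCCCO2)cc1 | starting material
4 | 5-bromo-2-{hydroxy[4-(oxan-2-yloxy)phenyl]methyl}-3-methoxyphenol (diastereomer mixture, racemic) | COc1cc(Br)cc(O)c1C(O)c1ccc(OC2CCCCO2)cc1 | intermediate
5 | 5-bromo-2-[(4-hydroxyphenyl)methyl]-3-methoxyphenol | COc1cc(Br)cc(O)c1Cc1ccc(O)cc1 | intermediate
6 | 3-vinylphenol (3-ethenylphenol) | C=Cc1cccc(O)c1 | starting material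
7 | 9-{2-[3-(9-borabicyclo[3.3.1]nonan-9-yloxy)phenyl]ethyl}-9-borabicyclo[3.3.1]nonane | C(Cc1cccc(OB2C3CCCC2CCC3)c1)B1C2CCCC1CCC2 | intermediate
8 | 5-[2-(3-hydroxyphenyl)ethyl]-2-[(4-hydroxyphenyl)methyl]-3-methoxyphenol (CNP0112925.0) | COc1cc(CCc2cccc(O)c2)cc(O)c1Cc1ccc(O)cc1 | target

**Step count**

Total steps: 4. Longest linear sequence: 4 steps (1 → 2 → 4 → 5 → 8).

**Steps most likely to fail**

Step 4. Oxidative addition into the electron-rich, phenoxide-bearing C5–Br bond may be slow. Protodeboronation or β-hydride elimination of the 2-arylethyl group, and interference of the free phenols with the borane, could then consume 7 before it couples. The fallback sets out from 5 and forms the same aryl C5–carbon bond at the alkyne oxidation level. A Sonogashira coupling of 5 with purchasable 3-ethynylphenol (C#Cc1cccc(O)c1; PdCl2(PPh3)2, CuI, Et3N, DMF, 70 °C), which tolerates free phenols, should give the diarylacetylene 5-[(3-hydroxyphenyl)ethynyl]-2-[(4-hydroxyphenyl)methyl]-3-methoxyphenol F1. Hydrogenation of F1 (H2, Pd/C, EtOAc/MeOH, rt) should then saturate the triple bond and come back to the route at 8.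

Step 3. The strongly stabilised benzhydryl cation, and the oxocarbenium ion from the THP group, may be captured by the electron-rich phenol rings of a second molecule faster than by the silane, which would lead to Friedel–Crafts oligomerisation. The fallback builds the diarylmethane without a cation and sets out from 2. Condensation of 2 with tosylhydrazide (MeOH, rt) should give the tosylhydrazone (E)-N'-[(4-bromo-2-hydroxy-6-methoxyphenyl)methylidene]-4-methylbenzenesulfonohydrazide F2. Metal-free reductive coupling of F2 with 4-hydroxyphenylboronic acid (K2CO3, dioxane, 110 °C; Barluenga coupling through the diazo compound, aryl shift from boron to carbon and protodeboronation) should give the diarylmethane directly and return to the route at 5, bypassing steps 2 and 3.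

Step 1. The stop after the first ether cleavage may not hold, so that over-demethylation to the resorcinol or incomplete conversion gives mixtures that are hard to separate. The fallback sets out from 1 and cleaves both ethers on purpose (BBr3 in excess, CH2Cl2, −78 °C → rt) to give 4-bromo-2,6-dihydroxybenzaldehyde F3. One hydroxyl of F3 is then methylated (MeI 1.0 equiv, Li2CO3, DMF, 40 °C). After the first methylation the remaining hydroxyl is held in a hydrogen bond to the formyl oxygen and should resist a second alkylation, so the sequence returns to the route at 2.

**Further compounds**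

F1 | step 4 | 5-[(3-hydroxyphenyl)ethynyl]-2-[(4-hydroxyphenyl)methyl]-3-methoxyphenol | COc1cc(C#Cc2cccc(O)c2)cc(O)c1Cc1ccc(O)cc1
F2 | step 3 | (E)-N'-[(4-bromo-2-hydroxy-6-methoxyphenyl)methylidene]-4-methylbenzenesulfonohydrazide | COc1cc(Br)cc(O)c1/C=N/NS(=O)(=O)c1ccc(C)cc1
F3 | step 1 | 4-bromo-2,6-dihydroxybenzaldehyde | O=Cc1c(O)cc(Br)cc1O
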